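Which way of charging gives the largest share of target in target plus trapped intermediate after 2.0 min?

| flask | substrate | partner | capture agent | temperature | remark | time |
|---|---|---|---|---|---|---|
| noon | 0.10 M | 0.095 M | 0.030 M | 55 °C | run made earlier |  |
| spring | 0.10 M | 0.095 M | 0.020 M | 70 °C | run made earlier |  |
| dawn | 0.10 M | 0.095 M | 0.045 M | 55 °C | run made earlier |  |
| summer | 0.10 M | 0.19 M | 0.030 M | 70 °C | run made earlier |  |
| grey | 0.10 M (fed, over 1.5 min) | 0.0950 M | 0.0300 M |  | the addition at 50 °C, then warmed to 70 °C; the feed brings no volume worth counting | 2.0 min |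
| teal | 0.10 M | 0.0950 M | 0.0300 M | 70 °C | everything together at the start | 2.0 min |
| blue | 0.10 M (fed, over 1.5 min) | 0.0950 M | 0.0300 M | 70 °C | all else is in the flask from the start; the feed brings no volume worth counting | 2.0 min |
| violet | 0.10 M | 0.0950 M (fed, over 1.5 min) | 0.0300 M | 70 °C | all else is in the flask from the start; the feed brings no volume worth counting | 2.0 min |

- the best flask by share of target in target plus trapped intermediate; "all alike" if 1.5 percentage points covers them all (grey / teal / blue / violet / all alike)
- share of target in target plus trapped intermediate at the end, grey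
- share of target in target plus trapped intermediate at the end, teal
- share of target in target plus trapped intermediate at the end, blue
- share of target in target plus trapped intermediate at the end, violet

| run | time / min | target / % | trapped intermediate / % |
|---|---|---|---|
| noon | 0.333 | 0.5 | 4.8 |
| noon | 0.667 | 5.0 | 11.5 |
| noon | 2.00 | 18.3 | 24.4 |
| noon | 4.00 | 25.9 | 25.6 |
| spring | 0.667 | 11.9 | 13.0 |
| spring | 1.33 | 13.8 | 15.0 |
| spring | 2.00 | 14.9 | 15.2 |
| spring | 2.50 | 15.2 | 15.1 |
| dawn | 0.417 | 2.1 | 9.9 |
| dawn | 0.833 | 6.8 | 21.0 |
| dawn | 2.00 | 17.4 | 33.0 |
| dawn | 5.00 | 23.8 | 37.9 |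
| summer | 0.333 | 12.6 | 11.0 |
| summer | 0.833 | 23.5 | 17.5 |
| summer | 1.50 | 24.4 | 18.0 |
| summer | 2.50 | 26.8 | 17.4 |

(each reading ± 0.5 percentage points)

- what was read earlier has a scatter of 0.5 percentage points, one standard deviation

Follow one molecule of substrate to the fork where it becomes target or trapped intermediate: its odds are the target rate over the trapping rate. From noon to dawn, [capture agent] rises by a factor 1.50, and trapped intermediate at 2.00 min rises by 1.35, more than target, which stays at 0.951 of its value. The odds also start low: noon reads 0.104 up to 0.333 min and a higher 0.672 in the next interval, a lag (induction period) that the first molecules lose to.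

At 70 °C, the spring trapping rate falls from 0.195 /min to 0.0302 /min of the charge, a factor 6.46. The target rate falls from 0.178 /min to 0.0287 /min, a factor 6.23. The two factors are close, so the ratio of target to trapped intermediate standing in spring moves from 0.915 at 0.667 min to 1.01 at 2.50 min. That gives a reading of what stands, not of what was formed, the stop constant, target over trapped intermediate standing at the stop, divided by partner charged over capture agent charged:

φ = (15.2% / 15.1%) / (0.095 M / 0.020 M) = 0.212

Summer reads 0.243. For teal, my own reckoning gives:

stop ratio = φ × 0.0950 M / 0.0300 M = 0.671, share = 40.2%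

This constant is read from a run charged all at once, lag included. Blue feeds its substrate over 1.5 min, longer than the first noon interval of 0.333 min, so this reckoning puts blue above teal and violet below it.

The forecast differs. It names grey, with grey 39%, teal 38%, blue 29% and violet 13%, holding that in blue “substrate arrives after activity has died”.

The flask gives blue: blue 44.9%, grey 39.3%, teal 39.1%, violet 31.7%.

    open intermediate + second intermediate → target (k = 0.757 /M/s, Ea = 43.0 kJ/mol)
    partner → second intermediate (k = 0.0509 /s, Ea = 96.0 kJ/mol)
    open intermediate + capture agent → trapped intermediate (k = 1.22 /M/s, Ea = 49.0 kJ/mol)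
    substrate ⇌ open intermediate (K = 0.410, k = 0.126 /s, Ea = 94.0 kJ/mol, ΔH = −54.0 kJ/mol)
    substrate + target → side product (k = 1.00 /M/s, Ea = 68.0 kJ/mol)
    (constants at 70 °C)

At 2.00 min, blue holds 0.0549 M of second intermediate, with partner at 0.222% of its charge. Blue's own stop constant comes to 0.257, above the 0.212 read from spring. A neighbour of blue with 0.024 M of partner has, by the spring constant, a stop ratio of 0.170 and a share of 14.5%; that flask gives 12.5%.

(The data stem from a simulated flask from invented constants; noise was put on by code.)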